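The runs were generated by integration with made-up constants; the scatter is artificial.

The constants of this flask are to be read from the earlier runs. The one worth carrying is the partner yield: target at its peak per partner charged.

| flask | starting material | partner | protic impurity | remark | time |
|---|---|---|---|---|---|
| east | 0.41 M | 0.18 M | 0.41 M | run made earlier |  |
| west | 0.41 M | 0.74 M | 0.41 M | run made earlier |  |
| south-west | 0.20 M | 0.369 M | 0.41 M | run made earlier |  |
| flask | 0.41 M | 0.369 M | 0.410 M |  | 2.0 min |

- east (time / s: target / %, starting material / %): 12.0: 11.2, 84.3; 15.0: 13.0, 83.1; 25.0: 17.2, 77.2; 30.0: 18.8, 75.8; 50.0: 19.0, 70.5; 60.0: 18.3, 68.5; 90.0: 16.2, 65.3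
- west (time / s: target / %, starting material / %): 12.0: 37.5, 49.4; 15.0: 44.0, 44.4; 25.0: 57.5, 32.3; 30.0: 60.7, 28.8; 50.0: 66.4, 20.5; 60.0: 66.4, 17.0; 90.0: 66.1, 13.0
- south-west (time / s: target / %, starting material / %): 12.0: 22.9, 69.0; 20.0: 34.2, 58.1; 30.0: 44.4, 50.2; 60.0: 51.1, 38.8; 90.0: 53.2, 34.5

(standard deviation of a reading: 0.5 percentage points)

1. when, up to 2.0 min, the flask holds most target
2. the amount of target, in percent of the starting material charged, at that time
3. the first time at which target reaches 27%, in the same percent, in min



The runs read clock by clock, in the order in which each shows itself:

1. First comes a gap. At the first west reading, 12.0 s, the starting material lost exceeds the target by 13 percentage points, so some material already stands in forms not read.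

2. Next comes consumption. The first east reading, scaled to this flask's partner, gives a time scale for starting material of 34.3 s. The first west reading, scaled the same way, gives 34.1 s, so the early loss follows the partner.

3. Then the rise ends. East target reads highest at 50.0 s, later than that time scale, and west reaches its highest reading there too. This flask's partner lies between theirs, so this reckoning puts its peak near that time, although south-west, with the flask's partner and less starting material, still reads higher at its last reading, 90.0 s, than at the one before.

4. Last comes the decline: east target loses 2.8 points in the following 40.0 s. That loss is less than the 19.0% read at the east peak, so the height of the peak is the number to reckon here.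

5. The partner yield, target concentration at the peak divided by partner concentration charged, reads 0.433 in east, with less partner than starting material. West, with more partner than starting material, reads 0.368. This flask also has less partner than starting material, so this reckoning carries the east yield over, which gives a peak of 39.0%.

The forecast says 1 min, 39% and 0.35 min, on the ground that “Target peaks when feed falls to match decay”, and its peak time is later than the one reckoned here.

The flask holds most target at 0.815 min, namely 38.0%, and reaches 27% at 0.280 min.

    starting material + partner → intermediate + released group (k = 0.110 M⁻¹ s⁻¹)
    intermediate → target (k = 0.250 s⁻¹)
    starting material + target → side product (k = 0.0210 M⁻¹ s⁻¹)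
    partner → decomposed reagent (k = 0.0230 s⁻¹)
    partner + protic impurity → quenched reagent (k = 0.0140 M⁻¹ s⁻¹)

That peak is a partner yield of 0.422 in this flask. The neighbouring flask keeps the same charges except for 0.15 M of partner, which is 0.366 equiv. The east yield, times the neighbour's partner and divided by the neighbour's starting material, gives 15.8%, and that neighbour holds 16.3% at best. Partner is the limiting reagent there, first to run out, with 0.052% of its charge left at 2.00 min and 69% of the starting material still present.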